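With the core numbered as a 1-tetralone (carbonyl C1, hydroxylated C3, fusion atoms C4a/C8a), ring B contains a β-hydroxy ketone, C1(=O)–C2–C3(OH). Breaking C2–C3 retrosynthetically gives an arene bearing COCH3 at C8a and CH2CHO at C4a, exactly what oxidative opening of a 3-methylindene delivers. The key step is a catalytic enantioselective intramolecular aldol addition of the acetyl methyl carbon (C2) to the aldehyde carbon (C3): one operation forms C2–C3, closes ring B and sets the (R)-carbinol. Its precursor, bis(benzyl ether) keto-aldehyde 23, is freed under neutral conditions from a stable indane cis-diol just before use. A dinuclear zinc catalyst is chosen because primary amines turn such 1,5-keto-aldehydes into isoquinolinium salts.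

Key step: step 14

Assumption: the (R,R)-ligand is assigned by analogy with the facial preference of intermolecular additions of aryl methyl ketones under this catalyst; should the tethered mode favour the opposite aldehyde face, the (S,S)-ligand would be used with no other change.

Step 1
Reactants: 1 1-bromo-3-chloro-5-methoxybenzene; 2 (3-ethoxy-3-oxopropyl)zinc bromide (0.5 M in THF)
Product: 3 ethyl 3-(3-chloro-5-methoxyphenyl)propanoate
Conditions: Pd(PPh3)4 (3 mol%), THF, 50 °C
Reagents that add atoms: none
Why: Negishi coupling in which zerovalent palladium inserts into C–Br far faster than into C–Cl, so the ester-stabilised zinc homoenolate replaces only bromine and the chloride is kept for the second coupling.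

Step 2
Reactants: 3 ethyl 3-(3-chloro-5-methoxyphenyl)propanoate; 4 (3-methylbutyl)zinc bromide (0.5 M in THF)
Product: 5 ethyl 3-[3-methoxy-5-(3-methylbutyl)phenyl]propanoate
Conditions: Pd(P(t-Bu)3)2 (3 mol%), THF/NMP, 100 °C
Reagents that add atoms: none
Why: Negishi coupling of the aryl chloride, enabled by the bulky electron-rich phosphine that promotes oxidative addition into C–Cl, with a primary alkylzinc halide that tolerates the ester.

Step 3
Reactants: 5 ethyl 3-[3-methoxy-5-(3-methylbutyl)phenyl]propanoate
Product: 6 ethyl 3-[2-bromo-5-methoxy-3-(3-methylbutyl)phenyl]propanoate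
Conditions: NBS, MeCN, 0 °C → rt
Reagents that add atoms: N-bromosuccinimide, O=C1CCC(=O)N1Br
Why: Electrophilic aromatic bromination, which for 3,5-dialkylanisoles in acetonitrile goes para to the methoxy group (the carbon between the two alkyl chains); the bromine then blocks that site and later serves as the coupling handle.

Step 4
Reactants: 6 ethyl 3-[2-bromo-5-methoxy-3-(3-methylbutyl)phenyl]propanoate
Product: 7 3-[2-bromo-5-methoxy-3-(3-methylbutyl)phenyl]propanoic acid
Conditions: LiOH, THF/MeOH/H2O, rt; then 1 M HCl
Reagents that add atoms: lithium hydroxide, [Li+].[OH-]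
Why: Ester saponification by acyl substitution with hydroxide, to which the aryl bromide and methyl ether are inert.

Step 5
Reactants: 7 3-[2-bromo-5-methoxy-3-(3-methylbutyl)phenyl]propanoic acid
Product: 10 4-bromo-7-hydroxy-5-(3-methylbutyl)-2,3-dihydro-1H-inden-1-one, via acid chloride 8 (not isolated), via methoxyindanone 9 (not isolated)
Conditions: (COCl)2, DMF (cat.), CH2Cl2, rt; then AlCl3 (3.5 equiv), CH2Cl2, 0 → 40 °C; 1 M HCl work-up
Reagents that add atoms: none
Why: Intramolecular Friedel–Crafts acylation in which the acylium ion, with the para position blocked by bromine, can only close onto the carbon ortho to the methoxy group, after which excess AlCl3 chelated between the new carbonyl and the peri oxygen removes the methyl group as chloromethane (chelation-assisted ether cleavage).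

Step 6
Reactants: 10 4-bromo-7-hydroxy-5-(3-methylbutyl)-2,3-dihydro-1H-inden-1-one
Product: 11 7-(benzyloxy)-4-bromo-5-(3-methylbutyl)-2,3-dihydro-1H-inden-1-one
Conditions: BnBr, K2CO3, DMF, 60 °C
Reagents that add atoms: benzyl bromide, BrCc1ccccc1
Why: Williamson ether synthesis on the potassium phenoxide, which installs a group that can be removed at the end under neutral conditions.

Step 7
Reactants: 11 7-(benzyloxy)-4-bromo-5-(3-methylbutyl)-2,3-dihydro-1H-inden-1-one
Product: 13 4-(benzyloxy)-7-bromo-3-methyl-6-(3-methylbutyl)-1H-indene, via tertiary indanol 12 (not isolated)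
Conditions: MeMgBr, THF, 0 °C; then p-TsOH·H2O (5 mol%), toluene, 50 °C
Reagents that add atoms: methylmagnesium bromide, C[Mg]Br
Why: Grignard addition to the indanone followed by acid-catalysed E1 dehydration of the tertiary benzylic alcohol to the conjugated, endocyclic trisubstituted alkene, which erases the racemic carbinol centre.

Step 8
Reactants: 13 4-(benzyloxy)-7-bromo-3-methyl-6-(3-methylbutyl)-1H-indene; 14 tributyl(1-ethoxyethenyl)stannane
Product: 16 1-[4-(benzyloxy)-3-methyl-6-(3-methylbutyl)-1H-inden-7-yl]ethan-1-one, via ethoxyvinyl arene 15 (not isolated)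
Conditions: Pd(PPh3)4 (5 mol%), toluene, 110 °C; then 1 M HCl, THF, rt
Reagents that add atoms: water, O
Why: Stille coupling that transfers the 1-ethoxyvinyl group without any strong base (the acidic indene CH2 is untouched), followed by acid hydrolysis of the enol ether to the methyl ketone.

Step 9
Reactants: 16 1-[4-(benzyloxy)-3-methyl-6-(3-methylbutyl)-1H-inden-7-yl]ethan-1-one
Product: 17 ({1-[4-(benzyloxy)-3-methyl-6-(3-methylbutyl)-1H-inden-7-yl]ethenyl}oxy)trimethylsilane
Conditions: TMSOTf, Et3N, CH2Cl2, 0 °C; pentane extraction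
Reagents that add atoms: trimethylsilyl trifluoromethanesulfonate, C[Si](C)(C)OS(=O)(=O)C(F)(F)F
Why: Soft enolisation and O-silylation of the methyl ketone, in which the amine base is too weak to deprotonate the indene CH2 and the acetyl group can enolise only towards its methyl carbon.

Step 10
Reactants: 17 ({1-[4-(benzyloxy)-3-methyl-6-(3-methylbutyl)-1H-inden-7-yl]ethenyl}oxy)trimethylsilane; 18 malonyl dichloride
Product: 20 6-[4-(benzyloxy)-3-methyl-6-(3-methylbutyl)-1H-inden-7-yl]-4-hydroxy-2H-pyran-2-one, via diketo acid chloride 19 (not isolated)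
Conditions: Et2O, −78 °C → rt
Reagents that add atoms: none
Why: Pyranone annulation of a silyl enol ether with malonyl dichloride, in which C-acylation at the unhindered terminal carbon (loss of chlorotrimethylsilane) is followed by lactonisation of the aryl ketone enol oxygen onto the second acid chloride and tautomerisation to the 4-hydroxy-2-pyranone.

Step 11
Reactants: 20 6-[4-(benzyloxy)-3-methyl-6-(3-methylbutyl)-1H-inden-7-yl]-4-hydroxy-2H-pyran-2-one
Product: 21 4-(benzyloxy)-6-[4-(benzyloxy)-3-methyl-6-(3-methylbutyl)-1H-inden-7-yl]-2H-pyran-2-one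
Conditions: BnBr, K2CO3, DMF, rt
Reagents that add atoms: benzyl bromide, BrCc1ccccc1
Why: O-alkylation of the potassium salt of the vinylogous acid at the C4 oxygen, which keeps the conjugated 2-pyranone and masks the acidic hydroxyl before the base-sensitive steps, while carbonate is too weak to deprotonate the indene.

Step 12
Reactants: 21 4-(benzyloxy)-6-[4-(benzyloxy)-3-methyl-6-(3-methylbutyl)-1H-inden-7-yl]-2H-pyran-2-one
Product: 22 4-(benzyloxy)-6-[(1RS,2SR)-7-(benzyloxy)-1,2-dihydroxy-1-methyl-5-(3-methylbutyl)-2,3-dihydro-1H-inden-4-yl]-2H-pyran-2-one (racemic cis-diol)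
Conditions: OsO4 (2 mol%), NMO, acetone/H2O, rt
Reagents that add atoms: N-methylmorpholine N-oxide, C[N+]1([O-])CCOCC1; water, O
Why: Catalytic syn-dihydroxylation, where the electron-rich trisubstituted indene alkene should react well before the push–pull C=C bonds of the pyranone; suprafacial addition gives the cis-diol as a racemate, and both centres are destroyed in step 13.

Step 13
Reactants: 22 4-(benzyloxy)-6-[(1RS,2SR)-7-(benzyloxy)-1,2-dihydroxy-1-methyl-5-(3-methylbutyl)-2,3-dihydro-1H-inden-4-yl]-2H-pyran-2-one
Product: 23 2-[2-acetyl-3-(benzyloxy)-6-[4-(benzyloxy)-2-oxo-2H-pyran-6-yl]-5-(3-methylbutyl)phenyl]acetaldehyde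
Conditions: NaIO4 on silica gel, CH2Cl2, rt; filtered, dried and used at once
Reagents that add atoms: none
Why: Malaprade glycol cleavage through the cyclic periodate ester of the cis-diol under neutral heterogeneous conditions, turning the tertiary carbinol into the acetyl group next to the benzyloxy-bearing carbon and the secondary carbinol into the aldehyde, with no chromatography of the labile keto-aldehyde.

Step 14
Reactants: 23 2-[2-acetyl-3-(benzyloxy)-6-[4-(benzyloxy)-2-oxo-2H-pyran-6-yl]-5-(3-methylbutyl)phenyl]acetaldehyde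
Product: 24 (3R)-8-(benzyloxy)-5-[4-(benzyloxy)-2-oxo-2H-pyran-6-yl]-3-hydroxy-6-(3-methylbutyl)-3,4-dihydronaphthalen-1(2H)-one
Conditions: 2,6-bis{[(2R)-2-(hydroxydiphenylmethyl)pyrrolidin-1-yl]methyl}-4-methylphenol ((R,R)-ProPhenol, 10 mol%), Et2Zn (20 mol%), Ph3P=S (15 mol%), 4 Å MS, THF, −20 °C, slow addition of 23 (final 0.02 M); then pH 7 phosphate buffer
Reagents that add atoms: none
Why: Proposed new method: the zinc alkoxide of the dinuclear catalyst deprotonates the unhindered methyl group of the C8a acetyl unit to a zinc enolate while the second zinc binds the aldehyde, so that the enolate carbon (future C2) adds to the aldehyde carbon (future C3) inside the chiral pocket and proton transfer releases the ketol; an enolate pathway is used because the acetyl carbonyl, flanked by the benzyloxy group and the CH2CHO arm, resists carbinolamine formation and because a primary amine would condense irreversibly with this 1,5-keto-aldehyde to an N-substituted 1-methylisoquinolinium salt. The closest known reaction is the intermolecular direct aldol addition of aryl methyl ketones to aldehydes under the same Et2Zn/ProPhenol catalysis, extended here to a ring-closing mode. Ring B closes in a 6-(enolendo)-exo-trig manner, with the enolate C=C inside and the aldehyde C=O outside the new six-membered ring. The C3 configuration is controlled by the ligand, the (R,R)-antipode being chosen to present to the enolate the aldehyde face that leads to the (R)-carbinol. The step needs site selectivity between two enolisable carbonyl groups and arrest at the ketol: the aldehyde-derived enolate could close only a four-membered ring (C4 onto C1) and so reverts, its intermolecular self-aldol being suppressed by high dilution, while −20 °C and a neutral buffered quench should keep the β-hydroxy ketone from dehydrating to the 1-naphthol.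

Step 15
Reactants: 24 (3R)-8-(benzyloxy)-5-[4-(benzyloxy)-2-oxo-2H-pyran-6-yl]-3-hydroxy-6-(3-methylbutyl)-3,4-dihydronaphthalen-1(2H)-one
Product: 25 (3R)-3,8-dihydroxy-5-(4-hydroxy-2-oxo-2H-pyran-6-yl)-6-(3-methylbutyl)-3,4-dihydronaphthalen-1(2H)-one
Conditions: H2 (1 atm), 10% Pd/C, EtOAc, rt, stopped after uptake of two equivalents
Reagents that add atoms: none
Why: Catalytic hydrogenolysis of both benzylic C–O bonds (aryl benzyl ether and vinylogous benzyl ester) under neutral conditions that neither touch the C3 stereocentre nor promote loss of water from the ketol.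

Compound list
1 | 1-bromo-3-chloro-5-methoxybenzene | COc1cc(Cl)cc(Br)c1 | starting material
2 | (3-ethoxy-3-oxopropyl)zinc bromide | CCOC(=O)CC[Zn]Br | starting material
3 | ethyl 3-(3-chloro-5-methoxyphenyl)propanoate | CCOC(=O)CCc1cc(Cl)cc(OC)c1 | intermediate
4 | (3-methylbutyl)zinc bromide | CC(C)CC[Zn]Br | starting material
5 | ethyl 3-[3-methoxy-5-(3-methylbutyl)phenyl]propanoate | CCOC(=O)CCc1cc(OC)cc(CCC(C)C)c1 | intermediate
6 | ethyl 3-[2-bromo-5-methoxy-3-(3-methylbutyl)phenyl]propanoate | CCOC(=O)CCc1cc(OC)cc(CCC(C)C)c1Br | intermediate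
7 | 3-[2-bromo-5-methoxy-3-(3-methylbutyl)phenyl]propanoic acid | OC(=O)CCc1cc(OC)cc(CCC(C)C)c1Br | intermediate
8 | 3-[2-bromo-5-methoxy-3-(3-methylbutyl)phenyl]propanoyl chloride | ClC(=O)CCc1cc(OC)cc(CCC(C)C)c1Br | intermediate (not isolated)
9 | 4-bromo-7-methoxy-5-(3-methylbutyl)-2,3-dihydro-1H-inden-1-one | COc1cc(CCC(C)C)c(Br)c2CCC(=O)c12 | intermediate (not isolated)
10 | 4-bromo-7-hydroxy-5-(3-methylbutyl)-2,3-dihydro-1H-inden-1-one | Oc1cc(CCC(C)C)c(Br)c2CCC(=O)c12 | intermediate
11 | 7-(benzyloxy)-4-bromo-5-(3-methylbutyl)-2,3-dihydro-1H-inden-1-one | O=C1CCc2c(Br)c(CCC(C)C)cc(OCc3ccccc3)c12 | intermediate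
12 | 7-(benzyloxy)-4-bromo-1-methyl-5-(3-methylbutyl)-2,3-dihydro-1H-inden-1-ol (racemic) | CC1(O)CCc2c(Br)c(CCC(C)C)cc(OCc3ccccc3)c12 | intermediate (not isolated)
13 | 4-(benzyloxy)-7-bromo-3-methyl-6-(3-methylbutyl)-1H-indene | CC1=CCc2c(Br)c(CCC(C)C)cc(OCc3ccccc3)c12 | intermediate
14 | tributyl(1-ethoxyethenyl)stannane | CCCC[Sn](CCCC)(CCCC)C(=C)OCC | starting material
15 | 4-(benzyloxy)-7-(1-ethoxyethenyl)-3-methyl-6-(3-methylbutyl)-1H-indene | CC1=CCc2c(C(=C)OCC)c(CCC(C)C)cc(OCc3ccccc3)c12 | intermediate (not isolated)
16 | 1-[4-(benzyloxy)-3-methyl-6-(3-methylbutyl)-1H-inden-7-yl]ethan-1-one | CC1=CCc2c(C(C)=O)c(CCC(C)C)cc(OCc3ccccc3)c12 | intermediate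
17 | ({1-[4-(benzyloxy)-3-methyl-6-(3-methylbutyl)-1H-inden-7-yl]ethenyl}oxy)trimethylsilane | CC1=CCc2c(C(=C)O[Si](C)(C)C)c(CCC(C)C)cc(OCc3ccccc3)c12 | intermediate
18 | malonyl dichloride | O=C(Cl)CC(=O)Cl | starting material
19 | 5-[4-(benzyloxy)-3-methyl-6-(3-methylbutyl)-1H-inden-7-yl]-3,5-dioxopentanoyl chloride | CC1=CCc2c(C(=O)CC(=O)CC(=O)Cl)c(CCC(C)C)cc(OCc3ccccc3)c12 | intermediate (not isolated)
20 | 6-[4-(benzyloxy)-3-methyl-6-(3-methylbutyl)-1H-inden-7-yl]-4-hydroxy-2H-pyran-2-one | CC1=CCc2c(-c3cc(O)cc(=O)o3)c(CCC(C)C)cc(OCc3ccccc3)c12 | intermediate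
21 | 4-(benzyloxy)-6-[4-(benzyloxy)-3-methyl-6-(3-methylbutyl)-1H-inden-7-yl]-2H-pyran-2-one | CC1=CCc2c(-c3cc(OCc4ccccc4)cc(=O)o3)c(CCC(C)C)cc(OCc3ccccc3)c12 | intermediate
22 | 4-(benzyloxy)-6-[(1RS,2SR)-7-(benzyloxy)-1,2-dihydroxy-1-methyl-5-(3-methylbutyl)-2,3-dihydro-1H-inden-4-yl]-2H-pyran-2-one (racemic cis-diol; the 1R,2S enantiomer is written) | C[C@]1(O)[C@@H](O)Cc2c(-c3cc(OCc4ccccc4)cc(=O)o3)c(CCC(C)C)cc(OCc3ccccc3)c12 | intermediate
23 | 2-[2-acetyl-3-(benzyloxy)-6-[4-(benzyloxy)-2-oxo-2H-pyran-6-yl]-5-(3-methylbutyl)phenyl]acetaldehyde | CC(C)CCc1cc(OCc2ccccc2)c(C(C)=O)c(CC=O)c1-c1cc(OCc2ccccc2)cc(=O)o1 | intermediate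
24 | (3R)-8-(benzyloxy)-5-[4-(benzyloxy)-2-oxo-2H-pyran-6-yl]-3-hydroxy-6-(3-methylbutyl)-3,4-dihydronaphthalen-1(2H)-one | CC(C)CCc1cc(OCc3ccccc3)c2c(c1-c1cc(OCc3ccccc3)cc(=O)o1)C[C@@H](O)CC2=O | intermediate
25 | (3R)-3,8-dihydroxy-5-(4-hydroxy-2-oxo-2H-pyran-6-yl)-6-(3-methylbutyl)-3,4-dihydronaphthalen-1(2H)-one | CC(C)CCc1cc(O)c2c(c1-c1cc(O)cc(=O)o1)C[C@@H](O)CC2=O | target

Total step count: 15. Longest linear sequence: 15 steps (1 → 25); the coupling partners 2, 4, 14 and 18 are purchased.

Steps most likely to fail

Step 14 (key step, proposed new method). Three processes threaten it: unproductive enolisation of the arylacetaldehyde followed by intermolecular self-aldol oligomerisation, weak facial discrimination in the tethered transition state, and base-promoted loss of water with aromatisation. The fallback uses known chemistry and sets out from 23. An ordinary base-mediated intramolecular aldol addition (catalytic DBU, THF, −40 °C, acetic acid quench) should close ring B without stereocontrol. This would give 24 together with its mirror image, (3S)-8-(benzyloxy)-5-[4-(benzyloxy)-2-oxo-2H-pyran-6-yl]-3-hydroxy-6-(3-methylbutyl)-3,4-dihydronaphthalen-1(2H)-one F1. Preparative chromatography on a polysaccharide chiral stationary phase would separate the two, and the (3R) component re-enters the route at 24.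

Step 10. The hydrogen chloride liberated may desilylate the enol ether before C-acylation, and the bifunctional acid chloride may grow chains instead of closing the lactone. The fallback sets out from 17 and builds the ring in two separate operations. A Lewis-acid-mediated C-acylation of the silyl enol ether with methyl 3-chloro-3-oxopropanoate (ZnCl2 cat., CH2Cl2, 0 °C) should give methyl 5-[4-(benzyloxy)-3-methyl-6-(3-methylbutyl)-1H-inden-7-yl]-3,5-dioxopentanoate F2. Base-induced lactonisation of this diketo ester (DBU, toluene, 80 °C, loss of methanol) would then rejoin the route at 20. The conjugated 3-methylindene is the thermodynamically preferred alkene isomer, so the amidine base should leave it in place.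

Step 13. The keto-aldehyde may undergo premature uncatalysed aldol closure, or lose water, on the slightly acidic support or during concentration; this would carry racemic ketol into step 14. The fallback sets out from 21, bypasses 22 and avoids both silica and water. Ozonolysis in CH2Cl2 at −78 °C to a Sudan Red 7B end point should consume the electron-rich indene alkene before the pyranone and give the bridged secondary ozonide, 4-(benzyloxy)-6-[4-(benzyloxy)-3-methyl-6-(3-methylbutyl)-1H-indene ozonide-7-yl]-2H-pyran-2-one (1,2,4-trioxolane spanning the former C2=C3 bond, racemic) F3. Reduction with PPh3 in the same flask returns to the route at 23, whose cold solution would go directly into step 14.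

Further compounds
F1 | step 14 | (3S)-8-(benzyloxy)-5-[4-(benzyloxy)-2-oxo-2H-pyran-6-yl]-3-hydroxy-6-(3-methylbutyl)-3,4-dihydronaphthalen-1(2H)-one | CC(C)CCc1cc(OCc3ccccc3)c2c(c1-c1cc(OCc3ccccc3)cc(=O)o1)C[C@H](O)CC2=O
F2 | step 10 | methyl 5-[4-(benzyloxy)-3-methyl-6-(3-methylbutyl)-1H-inden-7-yl]-3,5-dioxopentanoate | CC1=CCc2c(C(=O)CC(=O)CC(=O)OC)c(CCC(C)C)cc(OCc3ccccc3)c12
F3 | step 13 | secondary ozonide (1,2,4-trioxolane across the former indene C2=C3 bond) of 21, racemic | CC12OOC(O1)Cc3c(-c4cc(OCc5ccccc5)cc(=O)o4)c(CCC(C)C)cc(OCc4ccccc4)c23
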